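Ring B is taken apart across the acyl bond C5–C6 and the ring-fusion bond C3–C8, which also opens ring A, so the whole decalin reduces to one linear keto ester. A base-mediated Michael–Claisen bicyclization closes both rings in one operation: C3, made acidic by a temporary C4 ketone and the ring A diene, adds to C8 of the enoate, then C5 acylates at C6. The step exploits the 1,3-relation of the C6 ketone and C8 in ring B and allylic strain about the exocyclic C10=C11 and C7=C8 alkenes, which relay the C9 stereocentre to C8 and the cis ring fusion. The C4 oxygen is removed afterwards via the enol triflate.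

Key step: step 12

Remark on locants (used throughout): ring A = C1(CH3)=C2–C3–C8–C9–C10; ring B = C3–C4–C5(CH3)–C6(=O)–C7(CH3)–C8; exocyclic C10=C11–C12(OH)–CH3; side chain on C9 = C13=C14(CH3)–C15–C16(CH3) (epoxide)–C17=C18–C19O2H.

Step 1
Reactants: 1 (S)-glycidol, 2 methyl 2-(triphenyl-λ5-phosphanylidene)propanoate
Product: 4 methyl (2E)-2-methyl-3-[(2S)-oxiran-2-yl]prop-2-enoate, via (R)-oxirane-2-carbaldehyde 3 (not isolated)
Conditions: (COCl)2, DMSO, CH2Cl2, −78 °C; Et3N; then 2, −78 °C → rt
Reagents that add atoms: none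
Why: Swern oxidation followed by in-flask Wittig olefination with a stabilized ylide should give the (E)-enoate without isolating the volatile aldehyde; the epoxide carbon (later C9) comes unchanged from the chiral pool.

Step 2
Reactants: 5 (R)-but-3-yn-2-ol
Product: 6 (R)-(but-3-yn-2-yloxy)(tert-butyl)diphenylsilane
Conditions: t-BuPh2SiCl, imidazole, DMF, rt
Reagents that add atoms: tert-butyl(chloro)diphenylsilane, CC(C)(C)[Si](Cl)(c1ccccc1)c1ccccc1
Why: Standard silylation protects the future C12 alcohol (R, from the chiral pool) with a group that should outlast fluoride-promoted coupling, base, hydride and oxidation steps.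

Step 3
Reactants: 6 (R)-(but-3-yn-2-yloxy)(tert-butyl)diphenylsilane, 4 methyl (2E)-2-methyl-3-[(2S)-oxiran-2-yl]prop-2-enoate
Product: 9 methyl (2E,4S,7R)-7-[(tert-butyldiphenylsilyl)oxy]-4-(hydroxymethyl)-2-methyloct-2-en-5-ynoate, via lithium acetylide 7 (not isolated), via diethylalkynylalane 8 (not isolated)
Conditions: n-BuLi, toluene, −78 → 0 °C; Et2AlCl, 0 °C; then 4, −40 → 0 °C
Reagents that add atoms: none
Why: The Lewis-acidic alkynylalane should open the vinyl epoxide by SN2 attack at the allylic carbon (activated by the adjacent enoate π system) with inversion, which sets C9 and frees the C13 hydroxyl (alkynylalane epoxide opening).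

Step 4
Reactants: 9 methyl (2E,4S,7R)-7-[(tert-butyldiphenylsilyl)oxy]-4-(hydroxymethyl)-2-methyloct-2-en-5-ynoate
Product: 11 cyclic siloxane (2,2-dimethyl-1,2-oxasilolane with exocyclic C10=C11), via hydridosilyl ether 10 (not isolated)
Conditions: (HMe2Si)2NH, neat, rt; then Pt2[(CH2=CHSiMe2)2O]3 (zerovalent platinum, 0.5 mol %), THF, rt
Reagents that add atoms: 1,1,3,3-tetramethyldisilazane, C[SiH](C)N[SiH](C)C
Why: O-silylation and platinum-catalysed intramolecular syn-hydrosilylation (5-exo-dig) should place silicon on C10 and hydrogen on C11 on the same side, which fixes regiochemistry and the later C10=C11 geometry (C12 cis to C9).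

Step 5
Reactants: 12 but-2-yn-1-ol
Product: 13 (2Z)-3-iodobut-2-en-1-ol
Conditions: NaAlH2(OCH2CH2OCH3)2, THF, 0 °C → rt; then I2, −78 → 0 °C
Reagents that add atoms: iodine, II
Why: Hydroxyl-directed trans-hydroalumination of the propargylic alcohol and iodinolysis with retention should give the vinyl iodide with iodine cis to the CH2OH group (the future C3).

Step 6
Reactants: 13 (2Z)-3-iodobut-2-en-1-ol
Product: 14 (2Z)-1-bromo-3-iodobut-2-ene
Conditions: CBr4, PPh3, CH2Cl2, 0 °C
Reagents that add atoms: tetrabromomethane, BrC(Br)(Br)Br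
Why: The Appel reaction converts the primary allylic alcohol into the bromide without touching the vinyl iodide or the alkene geometry.

Step 7
Reactants: 15 propanal, 16 propane-1,3-dithiol
Product: 17 2-ethyl-1,3-dithiane
Conditions: BF3·OEt2 (cat.), CH2Cl2, 0 °C → rt
Reagents that add atoms: none
Why: Lewis-acid-catalysed dithioacetalization gives the masked propanoyl anion (future C4 carbonyl with C5 and its methyl).

Step 8
Reactants: 17 2-ethyl-1,3-dithiane, 14 (2Z)-1-bromo-3-iodobut-2-ene
Product: 19 2-ethyl-2-[(2Z)-3-iodobut-2-en-1-yl]-1,3-dithiane, via 2-ethyl-2-lithio-1,3-dithiane 18 (not isolated)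
Conditions: n-BuLi, THF, −30 °C; then 14, −78 °C
Reagents that add atoms: none
Why: Corey–Seebach alkylation: the soft lithiodithiane should displace the primary allylic bromide by SN2 at −78 °C faster than it exchanges with the vinyl iodide, forming the C3–C4 bond.

Step 9
Reactants: 11 cyclic siloxane, 19 2-ethyl-2-[(2Z)-3-iodobut-2-en-1-yl]-1,3-dithiane
Product: 20 methyl (2E,4S,5E,6Z)-5-{(2R)-2-[(tert-butyldiphenylsilyl)oxy]propylidene}-8-(2-ethyl-1,3-dithian-2-yl)-4-(hydroxymethyl)-2,6-dimethylocta-2,6-dienoate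
Conditions: Pd(dba)2 (zerovalent palladium, 5 mol %), n-Bu4NF (2 equiv), THF, rt
Reagents that add atoms: none
Why: Hiyama–Denmark cross-coupling of the fluoride-activated siloxane with the vinyl iodide forms the C1–C10 bond with retention at both alkenes, so the (Z)-C1=C2 and the C10=C11 geometries are fixed and the C13 alcohol is released.

Step 10
Reactants: 20 coupled dithiane alcohol
Product: 21 methyl (2E,4S,5E,6Z)-5-{(2R)-2-[(tert-butyldiphenylsilyl)oxy]propylidene}-4-(hydroxymethyl)-2,6-dimethyl-9-oxoundeca-2,6-dienoate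
Conditions: MeI, CaCO3, MeCN/H2O (9:1), 45 °C
Reagents that add atoms: water, O
Why: S-alkylative hydrolysis of the dithiane under buffered, near-neutral conditions should unmask the C4 ketone without moving the β,γ-double bond into conjugation.

Step 11
Reactants: 21 keto alcohol
Product: 22 methyl (2E,4S,5E,6Z)-5-{(2R)-2-[(tert-butyldiphenylsilyl)oxy]propylidene}-2,6-dimethyl-9-oxo-4-{[(triethylsilyl)oxy]methyl}undeca-2,6-dienoate
Conditions: Et3SiCl, imidazole, CH2Cl2, 0 °C
Reagents that add atoms: chlorotriethylsilane, CC[Si](Cl)(CC)CC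
Why: Silylation masks the C13 hydroxyl (so that it is not sulfonylated in step 13) with a group that step 16 can oxidize directly.

Step 12
Reactants: 22 linear keto ester
Product: 24 bicyclic dione (rings A plus B closed; C4/C6 diketone drawn as the C4 enol), via Michael adduct 23 (not isolated)
Conditions: KOC(CH3)3 (1.2 equiv), THF (0.005 M), −40 → 0 °C; then AcOH
Reagents that add atoms: none
Why: KOC(CH3)3 removes the C3 proton (alpha to the C4 ketone and allylic to the C1=C2/C10=C11 diene), the extended enolate adds through C3 to C8 of the tiglate-type enoate (C3–C8 bond, ring A), and after proton transfer the C5 enolate acylates the methyl ester (C5–C6 bond, ring B), the weakly basic potassium diketonate being the thermodynamic sink that pulls both reversible events forward. The closest known reaction type is the consecutive Michael–Claisen (3+3) synthesis of cyclohexane-1,3-diones from ketones and enoates, run here intramolecularly as a bicyclization. Ring A closes 6-(enolexo)-exo-trig and ring B closes 6-(enolendo)-exo-trig. C8 is controlled by C9: allylic 1,3-strain about C10=C11 and C7=C8 holds C9–H in the plane of both alkenes and C13 perpendicular to them, so C3 should add to the enoate face opposite C13 (C8–H anti to C9–H). C3 is controlled by geometry: with C13 and C7 axial on ring A only the C3 epimer with equatorial C4 (cis fusion) can reach C6, and C3 stays epimerizable until the Claisen closure, so the other epimer is funnelled; C5 and C7 are set thermodynamically in step 15. The step needs C3 rather than C5 to attack and C3 rather than C1 or C11 of the extended enolate to bond, which ring size secures (only the C3–C8 mode gives a six-membered ring), and it needs high dilution and low temperature to hold back intermolecular addition and vinylogous loss of the C12 silyloxy group.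

Step 13
Reactants: 24 bicyclic dione
Product: 25 C4 enol triflate (C4(OSO2CF3)=C5(CH3)–C6=O)
Conditions: (CF3SO2)2O, pyridine, CH2Cl2, −78 °C
Reagents that add atoms: trifluoromethanesulfonic anhydride, O=S(=O)(OS(=O)(=O)C(F)(F)F)C(F)(F)F
Why: O-sulfonylation of the vinylogous acid should occur at the less hindered C4 oxygen, which is flanked only by the in-plane C3–H (C2 is axial), whereas the C6 oxygen is shielded by the pseudo-equatorial C7 methyl.

Step 14
Reactants: 25 C4 enol triflate
Product: 26 enone (C4H=C5(CH3)–C6=O in ring B)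
Conditions: Pd(OAc)2 (5 mol %), PPh3, HCO2H, n-Bu3N, DMF, 60 °C
Reagents that add atoms: none
Why: Palladium-catalysed formate reduction of the vinylogous acyl triflate replaces the C4 oxygen by hydrogen, which removes the temporary activating group; the unactivated diene and silyl ethers should be inert.

Step 15
Reactants: 26 enone
Product: 27 bicyclic ketone (target core with CH2OSiEt3 on C9 and the silyl ether on C12)
Conditions: LiBH(sec-Bu)3, THF, −78 °C; MeOH; then DBU (cat.), CH2Cl2, rt
Reagents that add atoms: none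
Why: 1,4-Hydride addition to the β-unsubstituted enone gives the ketone, and base equilibration should place both the C5 and C7 methyl groups equatorial (5S,7R) in the cis-decalin conformer that the axial C13 group enforces (thermodynamic control).

Step 16
Reactants: 27 bicyclic ketone
Product: 28 C13 aldehyde
Conditions: (COCl)2, DMSO, CH2Cl2, −78 → −40 °C; then Et3N, −78 → 0 °C
Reagents that add atoms: none
Why: Swern conditions cleave and oxidize a primary triethylsilyl ether directly to the aldehyde while the secondary tert-butyldiphenylsilyl ether survives; the aldehyde is used at once to avoid epimerization at C9.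

Step 17
Reactants: 28 C13 aldehyde, 29 ethyl 2-(diethoxyphosphoryl)propanoate
Product: 30 (E)-enoate (C13=C14(CH3)–CO2Et)
Conditions: LiCl, DBU, MeCN, 0 °C
Reagents that add atoms: none
Why: Horner–Wadsworth–Emmons olefination under mild Masamune–Roush conditions should give the (E)-trisubstituted C13=C14 alkene fast enough at 0 °C to leave the α-stereocentre C9 untouched.

Step 18
Reactants: 30 (E)-enoate
Product: 31 diol (C15 allylic alcohol plus C6 carbinol as an inconsequential epimer mixture)
Conditions: (i-Bu)2AlH, CH2Cl2, −78 °C; aq. sodium potassium tartrate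
Reagents that add atoms: none
Why: The hydride reduces the ester to the allylic alcohol and, deliberately, the C6 ketone to the carbinol, which masks the ketone through the remaining hydride step and is re-oxidized in step 22.

Step 19
Reactants: 31 diol, 32 ethyl 2-(triphenyl-λ5-phosphanylidene)propanoate
Product: 34 (E,E)-dienoate (C13=C14(CH3)–C15=C16(CH3)–CO2Et), via enal 33 (not isolated)
Conditions: MnO2, toluene, rt → 70 °C
Reagents that add atoms: none
Why: MnO2 oxidizes only the allylic alcohol and the stabilized ylide traps the enal in the same flask (tandem oxidation–Wittig), which should give the (E)-C15=C16 alkene while the saturated C6 carbinol is left alone.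

Step 20
Reactants: 34 (E,E)-dienoate
Product: 35 dienol (C17 primary allylic alcohol)
Conditions: (i-Bu)2AlH, CH2Cl2, −78 °C; aq. sodium potassium tartrate
Reagents that add atoms: none
Why: 1,2-Reduction of the dienoate gives the allylic alcohol needed to direct the epoxidation.

Step 21
Reactants: 35 dienol
Product: 36 epoxy alcohol ((15S,16S)-epoxide with C17H2OH)
Conditions: Ti(OCH(CH3)2)4, L-(+)-diethyl tartrate, t-BuOOH, 4 Å molecular sieves, CH2Cl2, −20 °C
Reagents that add atoms: tert-butyl hydroperoxide, CC(C)(C)OO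
Why: Sharpless asymmetric epoxidation is confined to the alkene of the allylic alcohol and, with the L-(+)-tartrate, should deliver oxygen to the face that gives the (15S,16S)-epoxide (reagent control), the (E)-alkene geometry fixing the trans relationship.

Step 22
Reactants: 36 epoxy alcohol, 37 methyl 2-(triphenyl-λ5-phosphanylidene)acetate
Product: 39 silyl-protected methyl ester of the target, via keto epoxy aldehyde 38 (not isolated)
Conditions: Dess–Martin periodinane, NaHCO3, CH2Cl2, 0 °C → rt; then 37, rt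
Reagents that add atoms: none
Why: Buffered Dess–Martin oxidation converts the primary epoxy alcohol into the aldehyde and the C6 carbinol back into the ketone (C5 and C7 untouched), and the stabilized ylide then reacts only with the aldehyde to give the (E)-C17=C18 enoate.

Step 23
Reactants: 39 silyl-protected methyl ester
Product: 41 CNP0414188.1, via methyl ester 40 (not isolated)
Conditions: n-Bu4NF, THF, rt; then LiOH, THF/H2O, 0 °C; 0.1 M HCl to pH 5
Reagents that add atoms: lithium hydroxide, [Li+].[OH-]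
Why: Fluoride removes the C12 silyl ether and mild saponification frees the acid; acidification only to pH 5 should spare the doubly allylic epoxide, and C5 and C7 are already the thermodynamic epimers.

Compound list
1 | (S)-glycidol [(2S)-oxiran-2-ylmethanol] | OC[C@H]1CO1 | starting material
2 | methyl 2-(triphenyl-λ5-phosphanylidene)propanoate | COC(=O)C(C)=P(c1ccccc1)(c1ccccc1)c1ccccc1 | starting material
3 | (R)-oxirane-2-carbaldehyde | O=C[C@H]1CO1 | intermediate
4 | methyl (2E)-2-methyl-3-[(2S)-oxiran-2-yl]prop-2-enoate | COC(=O)/C(C)=C/[C@H]1CO1 | intermediate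
5 | (R)-but-3-yn-2-ol | C#C[C@@H](C)O | starting material
6 | (R)-(but-3-yn-2-yloxy)(tert-butyl)diphenylsilane | C#C[C@@H](C)O[Si](c1ccccc1)(c1ccccc1)C(C)(C)C | intermediate
7 | lithium acetylide of 6 | [Li]C#C[C@@H](C)O[Si](c1ccccc1)(c1ccccc1)C(C)(C)C | intermediate
8 | diethyl{(3R)-3-[(tert-butyldiphenylsilyl)oxy]but-1-yn-1-yl}alane | CC[Al](CC)C#C[C@@H](C)O[Si](c1ccccc1)(c1ccccc1)C(C)(C)C | intermediate
9 | methyl (2E,4S,7R)-7-[(tert-butyldiphenylsilyl)oxy]-4-(hydroxymethyl)-2-methyloct-2-en-5-ynoate | COC(=O)/C(C)=C/[C@H](CO)C#C[C@@H](C)O[Si](c1ccccc1)(c1ccccc1)C(C)(C)C | intermediate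
10 | O-dimethylsilyl (Si–H) ether of 9 at the primary alcohol | COC(=O)/C(C)=C/[C@H](CO[SiH](C)C)C#C[C@@H](C)O[Si](c1ccccc1)(c1ccccc1)C(C)(C)C | intermediate
11 | methyl (2E)-3-[(3E,4R)-3-{(2R)-2-[(tert-butyldiphenylsilyl)oxy]propylidene}-2,2-dimethyl-1,2-oxasilolan-4-yl]-2-methylprop-2-enoate | COC(=O)/C(C)=C/[C@@H]1CO[Si](C)(C)/C1=C/[C@@H](C)O[Si](c2ccccc2)(c2ccccc2)C(C)(C)C | intermediate
12 | but-2-yn-1-ol | CC#CCO | starting material
13 | (2Z)-3-iodobut-2-en-1-ol | C/C(I)=C/CO | intermediate
14 | (2Z)-1-bromo-3-iodobut-2-ene | C/C(I)=C/CBr | intermediate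
15 | propanal | CCC=O | starting material
16 | propane-1,3-dithiol | SCCCS | starting material
17 | 2-ethyl-1,3-dithiane | CCC1SCCCS1 | intermediate
18 | 2-ethyl-2-lithio-1,3-dithiane | CCC1([Li])SCCCS1 | intermediate
19 | 2-ethyl-2-[(2Z)-3-iodobut-2-en-1-yl]-1,3-dithiane | CCC1(C/C=C(C)\I)SCCCS1 | intermediate
20 | methyl (2E,4S,5E,6Z)-5-{(2R)-2-[(tert-butyldiphenylsilyl)oxy]propylidene}-8-(2-ethyl-1,3-dithian-2-yl)-4-(hydroxymethyl)-2,6-dimethylocta-2,6-dienoate | CCC1(C/C=C(C)\C(=C\[C@@H](C)O[Si](c2ccccc2)(c2ccccc2)C(C)(C)C)[C@@H](CO)/C=C(\C)C(=O)OC)SCCCS1 | intermediate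
21 | methyl (2E,4S,5E,6Z)-5-{(2R)-2-[(tert-butyldiphenylsilyl)oxy]propylidene}-4-(hydroxymethyl)-2,6-dimethyl-9-oxoundeca-2,6-dienoate | CCC(=O)C/C=C(C)\C(=C\[C@@H](C)O[Si](c1ccccc1)(c1ccccc1)C(C)(C)C)[C@@H](CO)/C=C(\C)C(=O)OC | intermediate
22 | methyl (2E,4S,5E,6Z)-5-{(2R)-2-[(tert-butyldiphenylsilyl)oxy]propylidene}-2,6-dimethyl-9-oxo-4-{[(triethylsilyl)oxy]methyl}undeca-2,6-dienoate | CCC(=O)C/C=C(C)\C(=C\[C@@H](C)O[Si](c1ccccc1)(c1ccccc1)C(C)(C)C)[C@@H](CO[Si](CC)(CC)CC)/C=C(\C)C(=O)OC | intermediate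
23 | Michael adduct: ring A closed, propanoyl on C3, CH(CH3)CO2CH3 arm on C8, CH2OSiEt3 on C9, silyloxypropylidene on C10 | CC1=C[C@@H](C(=O)CC)[C@@H]([C@@H](C)C(=O)OC)[C@H](CO[Si](CC)(CC)CC)/C1=C\[C@@H](C)O[Si](c1ccccc1)(c1ccccc1)C(C)(C)C | intermediate
24 | bicyclic C4/C6 dione (C4 enol form), cis-fused, CH2OSiEt3 on C9, silyl ether on C12 | CC1=C[C@H]2C(O)=C(C)C(=O)[C@H](C)[C@H]2[C@H](CO[Si](CC)(CC)CC)/C1=C\[C@@H](C)O[Si](c1ccccc1)(c1ccccc1)C(C)(C)C | intermediate
25 | C4 enol triflate of 24 | CC1=C[C@H]2C(OS(=O)(=O)C(F)(F)F)=C(C)C(=O)[C@H](C)[C@H]2[C@H](CO[Si](CC)(CC)CC)/C1=C\[C@@H](C)O[Si](c1ccccc1)(c1ccccc1)C(C)(C)C | intermediate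
26 | ring B enone (C4=C5, C6 ketone) | CC1=C[C@H]2C=C(C)C(=O)[C@H](C)[C@H]2[C@H](CO[Si](CC)(CC)CC)/C1=C\[C@@H](C)O[Si](c1ccccc1)(c1ccccc1)C(C)(C)C | intermediate
27 | (1S,2E,4aS,6S,8R,8aR)-2-{(2R)-2-[(tert-butyldiphenylsilyl)oxy]propylidene}-3,6,8-trimethyl-1-{[(triethylsilyl)oxy]methyl}-1,4a,5,6,8,8a-hexahydronaphthalen-7(2H)-one | CC1=C[C@H]2C[C@H](C)C(=O)[C@H](C)[C@H]2[C@H](CO[Si](CC)(CC)CC)/C1=C\[C@@H](C)O[Si](c1ccccc1)(c1ccccc1)C(C)(C)C | intermediate
28 | C13 aldehyde of the core (CHO on C9) | CC1=C[C@H]2C[C@H](C)C(=O)[C@H](C)[C@H]2[C@H](C=O)/C1=C\[C@@H](C)O[Si](c1ccccc1)(c1ccccc1)C(C)(C)C | intermediate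
29 | ethyl 2-(diethoxyphosphoryl)propanoate | CCOC(=O)C(C)P(=O)(OCC)OCC | starting material
30 | (E)-enoate: core with C13=C14(CH3)CO2Et on C9 | CC1=C[C@H]2C[C@H](C)C(=O)[C@H](C)[C@H]2[C@H](/C=C(\C)C(=O)OCC)/C1=C\[C@@H](C)O[Si](c1ccccc1)(c1ccccc1)C(C)(C)C | intermediate
31 | diol: C15 allylic alcohol and C6 carbinol (C6 epimers) | CC1=C[C@H]2C[C@H](C)C(O)[C@H](C)[C@H]2[C@H](/C=C(\C)CO)/C1=C\[C@@H](C)O[Si](c1ccccc1)(c1ccccc1)C(C)(C)C | intermediate
32 | ethyl 2-(triphenyl-λ5-phosphanylidene)propanoate | CCOC(=O)C(C)=P(c1ccccc1)(c1ccccc1)c1ccccc1 | starting material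
33 | (E)-enal (C15 aldehyde, C6 carbinol) | CC1=C[C@H]2C[C@H](C)C(O)[C@H](C)[C@H]2[C@H](/C=C(\C)C=O)/C1=C\[C@@H](C)O[Si](c1ccccc1)(c1ccccc1)C(C)(C)C | intermediate
34 | (E,E)-dienoate (C17 ethyl ester, C6 carbinol) | CC1=C[C@H]2C[C@H](C)C(O)[C@H](C)[C@H]2[C@H](/C=C(\C)/C=C(\C)C(=O)OCC)/C1=C\[C@@H](C)O[Si](c1ccccc1)(c1ccccc1)C(C)(C)C | intermediate
35 | (E,E)-dienol (C17 alcohol, C6 carbinol) | CC1=C[C@H]2C[C@H](C)C(O)[C@H](C)[C@H]2[C@H](/C=C(\C)/C=C(\C)CO)/C1=C\[C@@H](C)O[Si](c1ccccc1)(c1ccccc1)C(C)(C)C | intermediate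
36 | (15S,16S)-epoxy alcohol (C17 alcohol, C6 carbinol) | CC1=C[C@H]2C[C@H](C)C(O)[C@H](C)[C@H]2[C@H](/C=C(\C)[C@@H]2O[C@@]2(C)CO)/C1=C\[C@@H](C)O[Si](c1ccccc1)(c1ccccc1)C(C)(C)C | intermediate
37 | methyl 2-(triphenyl-λ5-phosphanylidene)acetate | COC(=O)C=P(c1ccccc1)(c1ccccc1)c1ccccc1 | starting material
38 | keto epoxy aldehyde (C6 ketone, C17 aldehyde) | CC1=C[C@H]2C[C@H](C)C(=O)[C@H](C)[C@H]2[C@H](/C=C(\C)[C@@H]2O[C@@]2(C)C=O)/C1=C\[C@@H](C)O[Si](c1ccccc1)(c1ccccc1)C(C)(C)C | intermediate
39 | methyl ester of the target with C12 tert-butyldiphenylsilyl ether | CC1=C[C@H]2C[C@H](C)C(=O)[C@H](C)[C@H]2[C@H](/C=C(\C)[C@@H]2O[C@@]2(C)/C=C/C(=O)OC)/C1=C\[C@@H](C)O[Si](c1ccccc1)(c1ccccc1)C(C)(C)C | intermediate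
40 | methyl ester of the target | CC1=C[C@H]2C[C@H](C)C(=O)[C@H](C)[C@H]2[C@H](/C=C(\C)[C@@H]2O[C@@]2(C)/C=C/C(=O)OC)/C1=C\[C@@H](C)O | intermediate
41 | CNP0414188.1: (2E)-3-[(2S,3S)-3-{(1E)-1-[(1R,2E,4aS,6S,8R,8aR)-2-[(2R)-2-hydroxypropylidene]-3,6,8-trimethyl-7-oxo-1,2,4a,5,6,7,8,8a-octahydronaphthalen-1-yl]prop-1-en-2-yl}-2-methyloxiran-2-yl]prop-2-enoic acid | CC1=C[C@H]2C[C@H](C)C(=O)[C@H](C)[C@H]2[C@H](/C=C(\C)[C@@H]2O[C@@]2(C)/C=C/C(=O)O)/C1=C\[C@@H](C)O | target

Total step count: 23. Longest linear sequence: 18 steps (1, 3, 4, 9–23).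

Steps most likely to fail

Step 12. Under the alkoxide the C1=C2 bond may migrate into conjugation with the C4 ketone, the extended enolate may expel the C12 silyloxy group, or the Michael closure may show poor facial selectivity. The fallback separates the two bond formations and avoids equilibrating base in the first one. It sets out from 22: soft enolization (Me3SiOSO2CF3, Et3N, CH2Cl2, −78 °C) should give the extended trimethylsilyl dienol ether F1. A catalytic silyl Lewis acid (Me3SiN(SO2CF3)2, CH2Cl2, −78 °C) then closes ring A by intramolecular Mukaiyama–Michael addition to the Michael adduct 23, which is now isolated. A separate Claisen (Dieckmann-type) closure with LiN(SiMe3)2 in THF (−78 → 0 °C) forms ring B, and the route is rejoined at 24.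

Step 13. Sulfonylation may lose regiocontrol between the two enol oxygens and occur at the C6 oxygen. The fallback replaces triflation and reduction by a Stork–Danheiser transposition that tolerates a regioisomer mixture. It sets out from 24: O-methylation (Me3SiCHN2, MeOH/toluene) gives the two vinylogous methyl esters, which are separated. The C6 methyl enol ether F2 is reduced at C4 with (i-Bu)2AlH to the allylic alcohol F3, and mild acid hydrolysis (oxalic acid, wet THF) with allylic transposition gives enone 26, where the route is rejoined. The C4 methyl enol ether is hydrolysed back to 24 and recycled.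

Step 3. The alane may attack the unhindered terminal carbon C13 of the epoxide instead of C9 (wrong regiochemistry of ring opening). The fallback uses hydroxyl-directed opening of a 2,3-epoxy alcohol, where attack at the distal carbon is enforced by chelation. It sets out from 6 (converted into alane 8 as in step 3) and commercial (Z)-but-2-ene-1,4-diol, and comes back at 9.
- Monosilylation (NaH, t-BuMe2SiCl) gives (2Z)-4-[(tert-butyldimethylsilyl)oxy]but-2-en-1-ol F4.
- Sharpless asymmetric epoxidation with L-(+)-diethyl tartrate gives the (2S,3R)-epoxy alcohol F5.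
- Alane 8 opens F5 at C3 with inversion to give the 1,2-diol F6.
- NaIO4 cleavage gives the α-alkynyl aldehyde F7, which is taken at once into a Wittig reaction with 2 to give the silyl-protected enoate F8.
- HF·pyridine removes the primary silyl ether to give 9.

Further compounds
F1 | step 12 | extended trimethylsilyl dienol ether of 22 (C4(OSiMe3)=C3) | CCC(O[Si](C)(C)C)=C/C=C(C)\C(=C\[C@@H](C)O[Si](c1ccccc1)(c1ccccc1)C(C)(C)C)[C@@H](CO[Si](CC)(CC)CC)/C=C(\C)C(=O)OC
F2 | step 13 | C6 methyl enol ether of 24 (C4 ketone, C5=C6(OCH3)) | CC1=C[C@H]2C(=O)C(C)=C(OC)[C@H](C)[C@H]2[C@H](CO[Si](CC)(CC)CC)/C1=C\[C@@H](C)O[Si](c1ccccc1)(c1ccccc1)C(C)(C)C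
F3 | step 13 | C4 allylic alcohol from F2 | CC1=C[C@H]2C(O)C(C)=C(OC)[C@H](C)[C@H]2[C@H](CO[Si](CC)(CC)CC)/C1=C\[C@@H](C)O[Si](c1ccccc1)(c1ccccc1)C(C)(C)C
F4 | step 3 | (2Z)-4-[(tert-butyldimethylsilyl)oxy]but-2-en-1-ol | OC/C=C\CO[Si](C)(C)C(C)(C)C
F5 | step 3 | {(2S,3R)-3-({[tert-butyl(dimethyl)silyl]oxy}methyl)oxiran-2-yl}methanol | OC[C@@H]1O[C@@H]1CO[Si](C)(C)C(C)(C)C
F6 | step 3 | (2R,3S,6R)-3-({[tert-butyl(dimethyl)silyl]oxy}methyl)-6-[(tert-butyldiphenylsilyl)oxy]hept-4-yne-1,2-diol | OC[C@H](O)[C@H](CO[Si](C)(C)C(C)(C)C)C#C[C@@H](C)O[Si](c1ccccc1)(c1ccccc1)C(C)(C)C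
F7 | step 3 | (2S,5R)-2-({[tert-butyl(dimethyl)silyl]oxy}methyl)-5-[(tert-butyldiphenylsilyl)oxy]hex-3-ynal | O=C[C@H](CO[Si](C)(C)C(C)(C)C)C#C[C@@H](C)O[Si](c1ccccc1)(c1ccccc1)C(C)(C)C
F8 | step 3 | tert-butyldimethylsilyl ether of 9 at the primary alcohol | COC(=O)/C(C)=C/[C@H](CO[Si](C)(C)C(C)(C)C)C#C[C@@H](C)O[Si](c1ccccc1)(c1ccccc1)C(C)(C)C
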